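**Retrosynthetic overview**

1. Numbering used throughout (germacrane type): C1 furanone ketone, C2, C3 enol-ether carbon, C4 (=C15H2), C5 (OH), C6 (lactone O), C7, C8 (isovalerate), C9 (CH2), C10 (quaternary; methyl C14; ring O), C11 (=C13H2), C12 lactone carbonyl.
2. Key disconnection: the C7–C8 bond of the nine-membered oxacycle O–C3–C4–C5–C6–C7–C8–C9–C10. The enabling feature is the exocyclic C11=C13 methylene on the lactone ring next to C7, with the C8 carbinol one bond further, which is a homoallylic-alcohol (SE2') retron. The lactone is therefore carried as a butenolide (C7=C11) with a CH2SiMe3 group at C13, and an intramolecular Hosomi–Sakurai addition to a C8 aldehyde closes the ring, sets C7 and C8 and unmasks the α-methylene lactone.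
3. Seco-aldehyde: the furanone ring comes from a gold-catalysed 5-endo-dig cyclisation of an α'-hydroxy ynone; C3–C4 comes from a Sonogashira coupling of a terminal alkyne (C10 from (R)-citramalic acid) with a 1-bromovinyl butenolide.
4. Butenolide half: a 2-silyloxy-3-(silylmethyl)furan serves as a double nucleophile for C6 and C7; its catalytic anti-selective vinylogous Mukaiyama aldol with 2-bromoacrolein sets C5 and C6.
5. Ring order: lactone ring first (furan, then butenolide), furanone ring second, nine-membered ring last (this closure also completes the ten-membered carbocycle); then C8 acylation and C5 desilylation.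

Key step: step 14

Remark: (R)-citramalic acid, 3-bromofuran-2(5H)-one and the bisphosphoramide catalyst are taken as purchasable; the (S,S)-catalyst is chosen on the premise that its (R,R)-antipode delivers nucleophiles to the Re face of aldehydes, and the antipodal catalyst is used if the sense proves opposite.

**Route**

Step 1
Reactants: 1 (R)-citramalic acid
Product: 2 2-[(4R)-2,2,4-trimethyl-5-oxo-1,3-dioxolan-4-yl]acetic acid
Conditions: 2,2-dimethoxypropane, p-TsOH·H2O (cat.), rt
Reagents that add atoms: 2,2-dimethoxypropane COC(C)(C)OC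
Why: Acid-catalysed transacetalisation ties the tertiary hydroxyl and its neighbouring carboxyl into the five-membered dioxolanone, which leaves the CH2CO2H carboxyl (future C8) free and does not touch the C10 stereocentre.

Step 2
Reactants: 2 2-[(4R)-2,2,4-trimethyl-5-oxo-1,3-dioxolan-4-yl]acetic acid
Product: 4 (3R)-3-hydroxy-3-methyloxolan-2-one, via hydroxyethyl dioxolanone 3 (not isolated)
Conditions: BH3·SMe2, THF, 0 °C to rt; MeOH; then p-TsOH·H2O (cat.), CH2Cl2, rt
Reagents that add atoms: none
Why: Borane reduces the free carboxylic acid much faster than the dioxolanone ester (chemoselective acid reduction), and acid then drives translactonisation of the new primary alcohol with loss of acetone.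

Step 3
Reactants: 4 (3R)-3-hydroxy-3-methyloxolan-2-one
Product: 5 (3R)-3-methyloxolane-2,3-diol (lactol; anomer mixture)
Conditions: i-Bu2AlH (2.2 equiv), CH2Cl2, −78 °C; aq. KNaC4H4O6
Reagents that add atoms: none
Why: Partial reduction of the γ-lactone should stop at the tetrahedral aluminium hemiacetal at low temperature, the first equivalent being consumed by the tertiary hydroxyl.

Step 4
Reactants: 5 (3R)-3-methyloxolane-2,3-diol; 6 ethynylmagnesium bromide
Product: 7 (3R)-3-methylhex-5-yne-1,3,4-triol (both C4 epimers)
Conditions: HC≡CMgBr (5 equiv), THF, 0 °C to rt; aq. NH4Cl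
Reagents that add atoms: none
Why: Grignard addition to the ring-opened hydroxy-aldehyde form of the lactol; the new carbinol (C1) forms as an epimer mixture, which does not matter because it is oxidised in step 11.

Step 5
Reactants: 8 3-bromofuran-2(5H)-one; 9 (trimethylsilyl)methylmagnesium chloride
Product: 11 3-[(trimethylsilyl)methyl]furan-2(5H)-one, via (trimethylsilyl)methylzinc chloride 10 (not isolated)
Conditions: 9, ZnCl2, THF, 0 °C; then 8, Pd(PPh3)4 (5 mol %), THF, rt to 45 °C
Reagents that add atoms: none
Why: Negishi coupling of an α-bromo enoate with an alkylzinc that has no β-hydrogen; the zinc reagent should not add to the lactone, and the product carries the allylsilane (C13–Si) needed in step 14.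

Step 6
Reactants: 11 3-[(trimethylsilyl)methyl]furan-2(5H)-one
Product: 12 tert-butyl(dimethyl)({3-[(trimethylsilyl)methyl]furan-2-yl}oxy)silane
Conditions: TBSOTf, Et3N, CH2Cl2, 0 °C
Reagents that add atoms: tert-butyldimethylsilyl trifluoromethanesulfonate CC(C)(C)[Si](C)(C)OS(=O)(=O)C(F)(F)F
Why: Soft enolisation of the butenolide at its γ-CH2 and O-silylation give the aromatic 2-silyloxyfuran (silyl dienol ether formation).

Step 7
Reactants: 13 acrolein
Product: 15 2-bromoprop-2-enal, via 2,3-dibromopropanal 14 (not isolated)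
Conditions: Br2, CH2Cl2, −78 °C; then Et3N, −78 to 0 °C
Reagents that add atoms: bromine BrBr
Why: Bromine addition to the alkene followed by E1cB loss of HBr from the α-bromo aldehyde returns the enal with bromine on the α-carbon (future C4).

Step 8
Reactants: 12 tert-butyl(dimethyl)({3-[(trimethylsilyl)methyl]furan-2-yl}oxy)silane; 15 2-bromoprop-2-enal
Product: 16 (5S)-5-[(1S)-2-bromo-1-hydroxyprop-2-en-1-yl]-3-[(trimethylsilyl)methyl]furan-2(5H)-one
Conditions: SiCl4, (S,S)-bisphosphoramide catalyst (binaphthyldiamine-derived, pentane-1,5-diyl-linked; 5 mol %), i-Pr2NEt (10 mol %), CH2Cl2, −78 °C; aq. KF/NaHCO3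
Reagents that add atoms: none
Why: In this Lewis-base-catalysed, SiCl4-mediated vinylogous Mukaiyama aldol the phosphoramide-bound trichlorosilyl cation activates the enal, the furan attacks through its γ-carbon (C6) in an open transition state that should give the anti adduct, and the (S,S)-catalyst should direct attack to the Si face of the aldehyde, so C5 and C6 are set together (the 1S descriptor at C5 reflects only the bromine substituent).

Step 9
Reactants: 16 (5S)-5-[(1S)-2-bromo-1-hydroxyprop-2-en-1-yl]-3-[(trimethylsilyl)methyl]furan-2(5H)-one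
Product: 17 (5S)-5-[(1S)-2-bromo-1-{[tert-butyl(dimethyl)silyl]oxy}prop-2-en-1-yl]-3-[(trimethylsilyl)methyl]furan-2(5H)-one
Conditions: TBSOTf, 2,6-lutidine, CH2Cl2, −78 °C
Reagents that add atoms: tert-butyldimethylsilyl trifluoromethanesulfonate CC(C)(C)[Si](C)(C)OS(=O)(=O)C(F)(F)F
Why: Silylation of the hindered secondary alcohol with a silyl triflate and a weak hindered base at low temperature should be much faster than enolisation of the butenolide, so C6 is not disturbed.

Step 10
Reactants: 7 (3R)-3-methylhex-5-yne-1,3,4-triol; 17 (5S)-5-[(1S)-2-bromo-1-{[tert-butyl(dimethyl)silyl]oxy}prop-2-en-1-yl]-3-[(trimethylsilyl)methyl]furan-2(5H)-one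
Product: 18 (5S)-5-[(1R,6R)-1-{[tert-butyl(dimethyl)silyl]oxy}-5,6,8-trihydroxy-6-methyl-2-methylideneoct-3-yn-1-yl]-3-[(trimethylsilyl)methyl]furan-2(5H)-one (both epimers at the propargylic carbinol)
Conditions: Pd(PPh3)4 (5 mol %), CuI (10 mol %), i-Pr2NEt, degassed DMF, rt to 40 °C
Reagents that add atoms: none
Why: Sonogashira coupling of the terminal alkyne with the 1-bromovinyl group forms C3–C4; free hydroxyls and the allylsilane are tolerated and no stereocentre is made.

Step 11
Reactants: 18 enyne triol
Product: 19 (5S)-5-[(1R,6R)-1-{[tert-butyl(dimethyl)silyl]oxy}-6,8-dihydroxy-6-methyl-2-methylidene-5-oxooct-3-yn-1-yl]-3-[(trimethylsilyl)methyl]furan-2(5H)-one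
Conditions: MnO2 (excess), CH2Cl2, rt
Reagents that add atoms: none
Why: Activated MnO2 oxidises only the propargylic secondary alcohol (chemoselective propargylic oxidation), leaving the primary and tertiary hydroxyls.

Step 12
Reactants: 19 α'-hydroxy ynone
Product: 20 (5S)-5-{(1R)-1-{[tert-butyl(dimethyl)silyl]oxy}-2-[(5R)-5-(2-hydroxyethyl)-5-methyl-4-oxo-4,5-dihydrofuran-2-yl]prop-2-en-1-yl}-3-[(trimethylsilyl)methyl]furan-2(5H)-one
Conditions: (4-CF3C6H4)3PAuCl (5 mol %), AgOTf (5 mol %), toluene, rt
Reagents that add atoms: none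
Why: Gold-catalysed 5-endo-dig cycloisomerisation of the α'-hydroxy ynone gives the 3(2H)-furanone; only the tertiary hydroxyl can reach the β-alkyne carbon (C3) through a five-membered closure, and C10 is retained.

Step 13
Reactants: 20 furanone primary alcohol
Product: 21 {(2R)-5-[(3R)-3-{[tert-butyl(dimethyl)silyl]oxy}-3-{(2S)-5-oxo-4-[(trimethylsilyl)methyl]-2,5-dihydrofuran-2-yl}prop-1-en-2-yl]-2-methyl-3-oxo-2,3-dihydrofuran-2-yl}acetaldehyde
Conditions: Dess–Martin periodinane, NaHCO3, CH2Cl2, 0 °C to rt; used crude
Reagents that add atoms: none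
Why: Dess–Martin oxidation of the only free hydroxyl under buffered, amine-free conditions, chosen because the aldehyde could lose the furanone oxygen from C10 by β-elimination under basic conditions.

Step 14
Reactants: 21 seco-aldehyde
Product: 22 (5R,6S,7R,8R,10R)-tricyclic alcohol (target skeleton with free C8–OH and C5–OTBS)
Conditions: BF3·OEt2 (3 equiv), CH2Cl2 (0.003 M), −78 to −20 °C; aq. NaHCO3
Reagents that add atoms: none
Why: BF3 activates the C8 aldehyde, which is attacked 9-exo-trig by C7 of the 2-(silylmethyl)butenolide in an SE2' (Hosomi–Sakurai) addition; loss of the silyl group from C13 moves the double bond to C11=C13, so one bond formation closes the nine-membered oxacycle (and with it the ten-membered carbocycle) and unmasks the α-methylene lactone. The closest known reaction type is the Lewis-acid-promoted inter- and intramolecular addition of 2-(alkoxycarbonyl)allylsilanes to aldehydes, used to make α-methylene-γ-lactones fused to medium rings. C7 is controlled by C6: the aldehyde should add to the butenolide face opposite the C5 substituent, the usual sense for γ-substituted butenolide nucleophiles and the approach that avoids eclipsing the forming C7–C8 bond with C6–C5, which gives the trans-fused lactone. C8 is controlled by an open synclinal transition state in which the tether holds C9 anti to the C7=C11 bond and the BF3-bound oxygen lies over the flat lactone carbonyl, away from the CH2SiMe3 terminus; this is attack on the Si face of the aldehyde and should give 8R, whereas a closed, metal-bridged transition state would give the 8S epimer. The step needs γ- over α-attack (secured by the allylsilane SE2' mechanism), cyclisation over oligomerisation (secured by high dilution and by the rigid furanone and butenolide rings that shorten the seco chain), and tolerance of the other π-systems (the furanone and C4=C15 alkenes are electron-poor and the C5 ether is a robust silyl group).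

Step 15
Reactants: 22 tricyclic alcohol; 23 3-methylbutanoic anhydride
Product: 24 (5R,6S,7R,8R,10R)-C5-O-TBS ether of the target
Conditions: DMAP (cat.), pyridine, CH2Cl2, 0 °C to rt
Reagents that add atoms: none
Why: DMAP-catalysed acyl transfer to the only free hydroxyl installs the isovalerate with retention at C8.

Step 16
Reactants: 24 C5-O-TBS ether of the target
Product: 25 CNP0409337.2 (target)
Conditions: HF·pyridine, pyridine, THF, 0 °C to rt
Reagents that add atoms: none
Why: Buffered fluoride cleavage of the allylic silyl ether should leave the ester, the α-methylene lactone and the furanone intact and does not affect any stereocentre.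

**Compound list**

1 | (R)-citramalic acid, (2R)-2-hydroxy-2-methylbutanedioic acid | OC(=O)C[C@@](C)(O)C(=O)O | starting material
2 | 2-[(4R)-2,2,4-trimethyl-5-oxo-1,3-dioxolan-4-yl]acetic acid | OC(=O)C[C@@]1(C)OC(C)(C)OC1=O | intermediate
3 | (5R)-5-(2-hydroxyethyl)-2,2,5-trimethyl-1,3-dioxolan-4-one | OCC[C@@]1(C)OC(C)(C)OC1=O | intermediate
4 | (3R)-3-hydroxy-3-methyloxolan-2-one | O=C1OCC[C@@]1(C)O | intermediate
5 | (3R)-3-methyloxolane-2,3-diol (anomer mixture) | OC1OCC[C@@]1(C)O | intermediate
6 | ethynylmagnesium bromide | C#C[Mg]Br | starting material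
7 | (3R)-3-methylhex-5-yne-1,3,4-triol (both C4 epimers) | OCC[C@@](C)(O)C(O)C#C | intermediate
8 | 3-bromofuran-2(5H)-one | O=C1OCC=C1Br | starting material
9 | (trimethylsilyl)methylmagnesium chloride | C[Si](C)(C)C[Mg]Cl | starting material
10 | (trimethylsilyl)methylzinc chloride | C[Si](C)(C)C[Zn]Cl | intermediate
11 | 3-[(trimethylsilyl)methyl]furan-2(5H)-one | O=C1OCC=C1C[Si](C)(C)C | intermediate
12 | tert-butyl(dimethyl)({3-[(trimethylsilyl)methyl]furan-2-yl}oxy)silane | CC(C)(C)[Si](C)(C)Oc1occc1C[Si](C)(C)C | intermediate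
13 | acrolein | C=CC=O | starting material
14 | 2,3-dibromopropanal | O=CC(Br)CBr | intermediate
15 | 2-bromoprop-2-enal | C=C(Br)C=O | intermediate
16 | (5S)-5-[(1S)-2-bromo-1-hydroxyprop-2-en-1-yl]-3-[(trimethylsilyl)methyl]furan-2(5H)-one | C=C(Br)[C@@H](O)[C@H]1OC(=O)C(C[Si](C)(C)C)=C1 | intermediate
17 | (5S)-5-[(1S)-2-bromo-1-{[tert-butyl(dimethyl)silyl]oxy}prop-2-en-1-yl]-3-[(trimethylsilyl)methyl]furan-2(5H)-one | C=C(Br)[C@@H](O[Si](C)(C)C(C)(C)C)[C@H]1OC(=O)C(C[Si](C)(C)C)=C1 | intermediate
18 | enyne triol, (5S)-5-[(1R,6R)-1-(TBS-oxy)-5,6,8-trihydroxy-6-methyl-2-methylideneoct-3-yn-1-yl]-3-[(trimethylsilyl)methyl]furan-2(5H)-one (both epimers at the propargylic carbinol) | OCC[C@@](C)(O)C(O)C#CC(=C)[C@@H](O[Si](C)(C)C(C)(C)C)[C@H]1OC(=O)C(C[Si](C)(C)C)=C1 | intermediate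
19 | α'-hydroxy ynone, (5S)-5-[(1R,6R)-1-(TBS-oxy)-6,8-dihydroxy-6-methyl-2-methylidene-5-oxooct-3-yn-1-yl]-3-[(trimethylsilyl)methyl]furan-2(5H)-one | OCC[C@@](C)(O)C(=O)C#CC(=C)[C@@H](O[Si](C)(C)C(C)(C)C)[C@H]1OC(=O)C(C[Si](C)(C)C)=C1 | intermediate
20 | furanone alcohol, (5S)-5-{(1R)-1-(TBS-oxy)-2-[(5R)-5-(2-hydroxyethyl)-5-methyl-4-oxo-4,5-dihydrofuran-2-yl]prop-2-en-1-yl}-3-[(trimethylsilyl)methyl]furan-2(5H)-one | OCC[C@@]1(C)OC(=CC1=O)C(=C)[C@@H](O[Si](C)(C)C(C)(C)C)[C@H]1OC(=O)C(C[Si](C)(C)C)=C1 | intermediate
21 | seco-aldehyde, {(2R)-5-[(3R)-3-(TBS-oxy)-3-{(2S)-5-oxo-4-[(trimethylsilyl)methyl]-2,5-dihydrofuran-2-yl}prop-1-en-2-yl]-2-methyl-3-oxo-2,3-dihydrofuran-2-yl}acetaldehyde | O=CC[C@@]1(C)OC(=CC1=O)C(=C)[C@@H](O[Si](C)(C)C(C)(C)C)[C@H]1OC(=O)C(C[Si](C)(C)C)=C1 | intermediate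
22 | (5R,6S,7R,8R,10R)-tricyclic alcohol: target skeleton with free C8–OH and C5–OTBS | C=C1C(=O)O[C@H]2[C@H]1[C@H](O)C[C@@]1(C)OC(=CC1=O)C(=C)[C@H]2O[Si](C)(C)C(C)(C)C | intermediate
23 | 3-methylbutanoic anhydride (isovaleric anhydride) | CC(C)CC(=O)OC(=O)CC(C)C | starting material
24 | (5R,6S,7R,8R,10R)-C5-O-TBS ether of the target | C=C1C(=O)O[C@H]2[C@H]1[C@H](OC(=O)CC(C)C)C[C@@]1(C)OC(=CC1=O)C(=C)[C@H]2O[Si](C)(C)C(C)(C)C | intermediate
25 | CNP0409337.2, (5R,6S,7R,8R,10R) | C=C1C(=O)O[C@H]2[C@H]1[C@H](OC(=O)CC(C)C)C[C@@]1(C)OC(=CC1=O)C(=C)[C@H]2O | target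

**Step count and risks**

Total steps: 16. Longest linear sequence: 11 steps (steps 1–4 then 10–16; equally steps 5, 6, 8, 9 then 10–16).

Most likely to fail, first: step 14. What may go wrong is attack on the Re face of the tethered aldehyde, for example through the alternative synclinal arrangement with the complexed oxygen next to C13, so that the ring closes with the wrong configuration at C8. The fallback corrects C8 by substitution instead of by facial selectivity. Setting out from 21, the same closure then gives the epimeric (8S)-alcohol F1, which is esterified with inversion under Mitsunobu conditions (3-methylbutanoic acid, PPh3, diisopropyl azodicarboxylate, toluene, 0 °C to rt). The SN2 displacement at C8 installs the isovalerate with the 8R configuration, and the fallback comes back to the route at 24.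

Second: step 8. What may go wrong is conjugate addition to, or polymerisation of, the α-bromoenal in competition with carbonyl addition, together with erosion of anti- and enantioselectivity for this unusual pair of partners. The fallback replaces the enal by an ynal whose β-position is blocked and builds the bromoalkene afterwards. Setting out from 12, the same catalyst system with commercial 3-(trimethylsilyl)prop-2-ynal should give propargylic alcohol F2. Silylation (TBSOTf, 2,6-lutidine, −78 °C) gives silyl ether F3. AgNO3-catalysed protodesilylation in aqueous acetone frees terminal alkyne F4 without touching the O-silyl or allylsilane groups. Syn-bromoboration with B-bromo-9-borabicyclo[3.3.1]nonane (CH2Cl2, 0 °C) gives (Z)-2-bromoalkenylborane F5, and protonolysis with acetic acid gives the 2-bromoalkene, so the fallback comes back to the route at 17.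

Third: step 10. What may go wrong is deprotonation of the butenolide at C6 under the amine and copper conditions, which would epimerise C6 or expel the C5 silyloxy group, together with slow oxidative addition to the hindered 1-bromovinyl unit. The fallback is a base-free Stille coupling. Setting out from 7, ZnBr2-catalysed stannylation with Bu3SnOMe (THF, rt) gives alkynylstannane F6, which is coupled with 17 (Pd(PPh3)4, DMF, 50 °C) under neutral conditions, and the fallback comes back to the route at 18.

**Further compounds**

F1 | step 14 | (5R,6S,7R,8S,10R)-C8 epimer of alcohol 22 | C=C1C(=O)O[C@H]2[C@H]1[C@@H](O)C[C@@]1(C)OC(=CC1=O)C(=C)[C@H]2O[Si](C)(C)C(C)(C)C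
F2 | step 8 | (5S)-5-[(1R)-1-hydroxy-3-(trimethylsilyl)prop-2-yn-1-yl]-3-[(trimethylsilyl)methyl]furan-2(5H)-one | C[Si](C)(C)C#C[C@@H](O)[C@H]1OC(=O)C(C[Si](C)(C)C)=C1
F3 | step 8 | (5S)-5-[(1R)-1-{[tert-butyl(dimethyl)silyl]oxy}-3-(trimethylsilyl)prop-2-yn-1-yl]-3-[(trimethylsilyl)methyl]furan-2(5H)-one | C[Si](C)(C)C#C[C@@H](O[Si](C)(C)C(C)(C)C)[C@H]1OC(=O)C(C[Si](C)(C)C)=C1
F4 | step 8 | (5S)-5-[(1R)-1-{[tert-butyl(dimethyl)silyl]oxy}prop-2-yn-1-yl]-3-[(trimethylsilyl)methyl]furan-2(5H)-one | C#C[C@@H](O[Si](C)(C)C(C)(C)C)[C@H]1OC(=O)C(C[Si](C)(C)C)=C1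
F5 | step 8 | (5S)-5-[(1S,2Z)-3-(9-borabicyclo[3.3.1]nonan-9-yl)-2-bromo-1-{[tert-butyl(dimethyl)silyl]oxy}prop-2-en-1-yl]-3-[(trimethylsilyl)methyl]furan-2(5H)-one | Br/C(=C\B1C2CCCC1CCC2)[C@@H](O[Si](C)(C)C(C)(C)C)[C@H]1OC(=O)C(C[Si](C)(C)C)=C1
F6 | step 10 | (3R)-3-methyl-6-(tributylstannyl)hex-5-yne-1,3,4-triol (both C4 epimers) | OCC[C@@](C)(O)C(O)C#C[Sn](CCCC)(CCCC)CCCC
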